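**Plan**

Numbering (germacrane): C1 ketone, C2H2, C3H2, C4(CH3)=C5H (Z), C6 lactone CH–O, C7=C11 butenolide alkene, C8 CHOAc, C9H2, C10(=C14H2), C12 lactone C=O, C13 CH2OAc.
Cuts: both acetates come off. Then C3–C4 of the ten-membered ring is cut (to alkenyl iodide/cyclopropanol 26), then C8–C9 (to butenolide aldehyde 15 and allylstannane 23), then C7–C8, C11–C13 and C6–C7 (to enal 4, methyl propiolate, a vinylcopper and a chloromethyl silyl ether).
Enabling feature: C3 lies β to the C1 carbonyl, so C1–C2–C3 is a latent cyclopropanol (a homoenolate), and C4 is an sp2 carbon that can carry iodine. The Z C4=C5 alkene and the flat butenolide ring hold the two arms on the adjacent ring atoms C6 and C7 on the same side.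
Forward order: the butenolide ring is made first (steps 1–7), the C9–C10–C1 arm is joined at C8–C9 (step 11), and the ten-membered ring is closed last (step 14). That closure also releases the α-methylene ketone. Silyl groups are then exchanged for acetates.
Stereochemistry: C6 comes from a catalytic asymmetric alkynylation (step 3) and C8 from a catalyst-controlled Keck allylation (step 11). The Z C4=C5 geometry comes from trans-hydroalumination/iodination (step 1), and the C7=C11 geometry from syn-carbocupration (step 5).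

Key step: step 14

Remark: the antipodes of ProPhenol and BINOL are assigned from the accepted transition-state models for additions to enals.

**Step 1**
Reactants: 1 but-2-yn-1-ol
Product: 3 (Z)-3-iodobut-2-en-1-ol, via cyclic alkenylaluminate 2 (not isolated)
Conditions: NaAlH2(OCH2CH2OMe)2 (1.3 equiv), THF, 0 °C to rt; then I2 (1.5 equiv), THF, −78 °C to 0 °C
Reagents that add atoms: iodine, II
Why: Hydroxyl-directed trans-hydroalumination of the propargylic alcohol places aluminium on C4 inside a five-membered chelate, and iodinolysis with retention should leave iodine cis to the carbinol carbon, which fixes the Z geometry of C4=C5.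

**Step 2**
Reactants: 3 (Z)-3-iodobut-2-en-1-ol
Product: 4 (Z)-3-iodobut-2-enal
Conditions: activated MnO2 (15 equiv), CH2Cl2, rt, dark; used at once
Reagents that add atoms: none
Why: Neutral heterogeneous allylic alcohol oxidation should give the enal without Z/E scrambling or loss of the alkenyl iodide.

**Step 3**
Reactants: 4 (Z)-3-iodobut-2-enal; 5 methyl propiolate
Product: 7 methyl (4R,5Z)-4-hydroxy-6-iodohept-5-en-2-ynoate, via alkynylzinc 6 (not isolated)
Conditions: (S,S)-ProPhenol (20 mol %), Ph3P=O (40 mol %), Me2Zn (3 equiv), 5 (3 equiv), toluene, 0–4 °C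
Reagents that add atoms: none
Why: In the dinuclear zinc ProPhenol alkynylation of enals, the chiral pocket binds the aldehyde and the zinc alkynylide side by side and should deliver the alkynyl group to the Si face, which sets C6 as R under catalyst control.

**Step 4**
Reactants: 7 methyl (4R,5Z)-4-hydroxy-6-iodohept-5-en-2-ynoate
Product: 8 methyl (4R,5Z)-6-iodo-4-(triethylsilyloxy)hept-5-en-2-ynoate
Conditions: TESCl (1.2 equiv), imidazole (2 equiv), CH2Cl2, 0 °C
Reagents that add atoms: chlorotriethylsilane, CC[Si](Cl)(CC)CC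
Why: Standard silylation masks the acidic hydroxyl before the organocopper step and does not touch C6.

**Step 5**
Reactants: 8 methyl (4R,5Z)-6-iodo-4-(triethylsilyloxy)hept-5-en-2-ynoate; 9 vinylmagnesium bromide; 10 (triisopropylsilyloxy)methyl chloride
Product: 12 methyl (2Z,4R,5Z)-3-ethenyl-6-iodo-4-(triethylsilyloxy)-2-[(triisopropylsilyloxy)methyl]hepta-2,5-dienoate, via alkenylcopper 11 (not isolated)
Conditions: 9 and CuBr·SMe2 (1.5 equiv each), THF, −78 °C; add 8, −78 °C; then DMPU, 10 (3 equiv), −78 to −20 °C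
Reagents that add atoms: none
Why: Syn-carbocupration of the alkynoate puts the vinyl group on C7 and copper on C11, and trapping the alkenylcopper with the α-chloro ether with retention (tandem carbocupration/alkylation of alkynoates) should leave C6 and the ester cis on the tetrasubstituted alkene.

**Step 6**
Reactants: 12 methyl (2Z,4R,5Z)-3-ethenyl-6-iodo-4-(triethylsilyloxy)-2-[(triisopropylsilyloxy)methyl]hepta-2,5-dienoate
Product: 14 (5R)-4-ethenyl-5-[(1Z)-2-iodoprop-1-en-1-yl]-3-[(triisopropylsilyloxy)methyl]furan-2(5H)-one, via hydroxy ester 13 (not isolated)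
Conditions: PPTS (0.2 equiv), MeOH, rt
Reagents that add atoms: none
Why: Mild solvolysis removes the secondary triethylsilyl ether but not the primary triisopropylsilyl ether, and the Z γ-hydroxy enoate should lactonise spontaneously with the C6–O bond intact, so C6 is retained.

**Step 7**
Reactants: 14 (5R)-4-ethenyl-5-[(1Z)-2-iodoprop-1-en-1-yl]-3-[(triisopropylsilyloxy)methyl]furan-2(5H)-one
Product: 15 (2R)-2-[(1Z)-2-iodoprop-1-en-1-yl]-5-oxo-4-[(triisopropylsilyloxy)methyl]-2,5-dihydrofuran-3-carbaldehyde
Conditions: OsO4 (4 mol %), NaIO4 (4 equiv), 2,6-lutidine (2 equiv), dioxane/H2O 3:1, rt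
Reagents that add atoms: osmium tetroxide (oxygen carrier), O=[Os](=O)(=O)=O; sodium periodate, [Na+].[O-]I(=O)(=O)=O
Why: Lemieux–Johnson cleavage should select the monosubstituted vinyl group, because the iodoalkene and the tetrasubstituted butenolide alkene are too hindered and electron-poor for osmylation.

**Step 8**
Reactants: 16 (1-ethoxycyclopropoxy)trimethylsilane; 17 isopropenylmagnesium bromide
Product: 20 1-(prop-1-en-2-yl)cyclopropan-1-ol, via 1-ethoxycyclopropanol 18 (not isolated), via cyclopropanone 19 (not isolated)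
Conditions: MeOH, rt, then evaporate; 17 (2.5 equiv), THF, 0 to 40 °C
Reagents that add atoms: none
Why: This is the classical hemiacetal route to 1-alkenylcyclopropanols: the first equivalent of Grignard reagent deprotonates the hemiacetal, its magnesium salt collapses to cyclopropanone, and the second equivalent adds to the carbonyl.

**Step 9**
Reactants: 20 1-(prop-1-en-2-yl)cyclopropan-1-ol
Product: 22 1-[3-(tributylstannyl)prop-1-en-2-yl]cyclopropan-1-ol, via dilithio dianion 21 (not isolated)
Conditions: nBuLi (2.2 equiv), TMEDA (2.2 equiv), Et2O, 0 °C to rt; then Bu3SnCl (1.0 equiv), −78 °C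
Reagents that add atoms: tributyltin chloride, CCCC[Sn](Cl)(CCCC)CCCC
Why: Alkoxide-directed allylic lithiation (as for the methallyl alcohol dianion) followed by carbon-selective stannylation should give a single allylstannane, because the two allyl termini are equivalent.

**Step 10**
Reactants: 22 1-[3-(tributylstannyl)prop-1-en-2-yl]cyclopropan-1-ol
Product: 23 tributyl{2-[1-(triethylsilyloxy)cyclopropyl]prop-2-en-1-yl}stannane
Conditions: TESCl (1.3 equiv), imidazole (2.5 equiv), DMF, rt
Reagents that add atoms: chlorotriethylsilane, CC[Si](Cl)(CC)CC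
Why: Acid-free silylation masks the cyclopropanol so that it cannot exchange with the titanium catalyst of the next step, and it leaves the acid-sensitive allylstannane intact.

**Step 11**
Reactants: 15 (2R)-2-[(1Z)-2-iodoprop-1-en-1-yl]-5-oxo-4-[(triisopropylsilyloxy)methyl]-2,5-dihydrofuran-3-carbaldehyde; 23 tributyl{2-[1-(triethylsilyloxy)cyclopropyl]prop-2-en-1-yl}stannane
Product: 24 (5R)-4-{(1S)-1-hydroxy-3-[1-(triethylsilyloxy)cyclopropyl]but-3-en-1-yl}-5-[(1Z)-2-iodoprop-1-en-1-yl]-3-[(triisopropylsilyloxy)methyl]furan-2(5H)-one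
Conditions: (S)-BINOL (20 mol %), Ti(OiPr)4 (10 mol %), 4 Å MS, 23 (1.5 equiv), CH2Cl2, −20 °C
Reagents that add atoms: none
Why: In the Keck asymmetric allylation the (S)-BINOL–titanium Lewis acid shields one aldehyde face, so the 2-substituted allylstannane should give the 8S alcohol under catalyst control, in a neutral medium that spares the C6 hydrogen and with loss of tin faster than cyclopropane enlargement.

**Step 12**
Reactants: 24 (5R)-4-{(1S)-1-hydroxy-3-[1-(triethylsilyloxy)cyclopropyl]but-3-en-1-yl}-5-[(1Z)-2-iodoprop-1-en-1-yl]-3-[(triisopropylsilyloxy)methyl]furan-2(5H)-one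
Product: 25 (5R)-4-{(1S)-1-(tert-butyldimethylsilyloxy)-3-[1-(triethylsilyloxy)cyclopropyl]but-3-en-1-yl}-5-[(1Z)-2-iodoprop-1-en-1-yl]-3-[(triisopropylsilyloxy)methyl]furan-2(5H)-one
Conditions: TBSOTf (1.2 equiv), 2,6-lutidine (2 equiv), CH2Cl2, −78 °C
Reagents that add atoms: tert-butyldimethylsilyl triflate, CC(C)(C)[Si](C)(C)OS(=O)(=O)C(F)(F)F
Why: Silyl triflate silylation of the hindered secondary alcohol at low temperature with a weak base should avoid silyloxyfuran formation, and it removes a hydroxyl that could bind palladium in step 14.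

**Step 13**
Reactants: 25 (5R)-4-{(1S)-1-(tert-butyldimethylsilyloxy)-3-[1-(triethylsilyloxy)cyclopropyl]but-3-en-1-yl}-5-[(1Z)-2-iodoprop-1-en-1-yl]-3-[(triisopropylsilyloxy)methyl]furan-2(5H)-one
Product: 26 (5R)-4-[(1S)-1-(tert-butyldimethylsilyloxy)-3-(1-hydroxycyclopropyl)but-3-en-1-yl]-5-[(1Z)-2-iodoprop-1-en-1-yl]-3-[(triisopropylsilyloxy)methyl]furan-2(5H)-one
Conditions: PPTS (0.1 equiv), MeOH/CH2Cl2 1:4, 0 °C
Reagents that add atoms: none
Why: Graded silyl ether solvolysis should cleave the tied-back cyclopropyl triethylsilyl ether much faster than the hindered secondary TBS and primary TIPS ethers, and the acid is too weak to protonate the alkene and trigger ring enlargement.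

**Step 14**
Reactants: 26 (5R)-4-[(1S)-1-(tert-butyldimethylsilyloxy)-3-(1-hydroxycyclopropyl)but-3-en-1-yl]-5-[(1Z)-2-iodoprop-1-en-1-yl]-3-[(triisopropylsilyloxy)methyl]furan-2(5H)-one
Product: 29 (6R,8S)-8-(tert-butyldimethylsilyloxy)-13-(triisopropylsilyloxy)-1-oxogermacra-4Z,7(11),10(14)-trien-12,6-olide, via palladium cyclopropoxide 27 (not isolated), via palladium homoenolate 28 (not isolated)
Conditions: Pd2(dba)3 (10 mol %), XPhos (24 mol %), powdered K3PO4 (3 equiv), toluene, 50 °C, 26 added by syringe pump over 12 h (final 1 mM)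
Reagents that add atoms: none
Why: Proposed new method: zerovalent palladium should insert into the C4–iodine bond of 26 with retention of the Z geometry, phosphate-assisted exchange of iodide for the only free hydroxyl should give the alkenylpalladium cyclopropoxide 27, strain-releasing β-carbon elimination (either of the two equivalent C1–CH2 bonds) should open it to the ketone-chelated palladium homoenolate 28, and C(sp3)–C(sp2) reductive elimination should forge C3–C4. The closest known reaction type is the palladium-catalysed ring-opening cross-coupling of cyclopropanols with aryl or alkenyl halides, documented intermolecularly and for closing seven-membered carbocycles, but not for a ten-membered ring or for a 1-alkenylcyclopropanol. The ten-membered carbocycle closes by contraction of the eleven-membered palladacycle 28 in the reductive elimination, not by exo or endo attack on a π bond, and the same event releases the C1 ketone in conjugation to the C10 methylene, which therefore never has to be carried through the route. No stereocentre is formed; C6 and C8 are spectators and the C4=C5 geometry is inherited from the iodide. The step needs ring closure to outrun oligomerisation, 7-exo Heck insertion into C10=C14, semipinacol ring enlargement, β-hydride loss from 28 and epimerisation at C6. The Z alkene and the flat butenolide hold both arms on the adjacent ring atoms C6 and C7 on the same side, slow addition keeps the concentration low, oxygen–palladium bond formation at the unhindered cyclopropanol should be faster than insertion of a 1,1-disubstituted alkene flanked by a quaternary carbon, neutral phosphine-bound divalent palladium is a poor π-acid, the bulky biaryl phosphine together with carbonyl chelation favours reductive elimination over β-hydride loss, and the insoluble weak base spares the C6 hydrogen.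

**Step 15**
Reactants: 29 (6R,8S)-8-(tert-butyldimethylsilyloxy)-13-(triisopropylsilyloxy)-1-oxogermacra-4Z,7(11),10(14)-trien-12,6-olide
Product: 30 (6R,8S)-8,13-dihydroxy-1-oxogermacra-4Z,7(11),10(14)-trien-12,6-olide
Conditions: HF·pyridine, MeCN, 0 °C to rt (plastic vessel)
Reagents that add atoms: none
Why: Acidic fluoride desilylation removes both silyl ethers without the basic conditions that would endanger C6 or the α-methylene ketone.

**Step 16**
Reactants: 30 (6R,8S)-8,13-dihydroxy-1-oxogermacra-4Z,7(11),10(14)-trien-12,6-olide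
Product: 31 (6R,8S)-8,13-diacetoxy-1-oxogermacra-4Z,7(11),10(14)-trien-12,6-olide (target CNP0239761.1)
Conditions: Ac2O (4 equiv), pyridine (8 equiv), DMAP (5 mol %), CH2Cl2, 0 °C
Reagents that add atoms: acetic anhydride, CC(=O)OC(C)=O
Why: Standard acylation of the primary and secondary alcohols proceeds with retention at C8, and it installs the elimination-prone C13 acetate only after all base- and palladium-mediated steps are over.

**Compound list**

1 | but-2-yn-1-ol | CC#CCO | starting material
2 | sodium 2,2-bis(2-methoxyethoxy)-3-methyl-2,5-dihydro-1,2-oxaluminol-2-uide (cyclic alkenylaluminate) | CC1=CCO[Al-]1(OCCOC)OCCOC.[Na+] | intermediate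
3 | (Z)-3-iodobut-2-en-1-ol | OC/C=C(/C)I | intermediate
4 | (Z)-3-iodobut-2-enal | O=C/C=C(/C)I | intermediate
5 | methyl propiolate | C#CC(=O)OC | starting material
6 | methyl(3-methoxy-3-oxoprop-1-yn-1-yl)zinc (alkynylzinc) | C[Zn]C#CC(=O)OC | intermediate
7 | methyl (4R,5Z)-4-hydroxy-6-iodohept-5-en-2-ynoate | O[C@@H](C#CC(=O)OC)/C=C(/C)I | intermediate
8 | methyl (4R,5Z)-6-iodo-4-(triethylsilyloxy)hept-5-en-2-ynoate | CC[Si](CC)(CC)O[C@@H](C#CC(=O)OC)/C=C(/C)I | intermediate
9 | vinylmagnesium bromide | C=C[Mg]Br | starting material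
10 | (triisopropylsilyloxy)methyl chloride | ClCO[Si](C(C)C)(C(C)C)C(C)C | starting material
11 | alkenylcopper from syn-addition (copper on C11, vinyl on C7, cis to each other) | COC(=O)/C([Cu])=C(/C=C)[C@H](O[Si](CC)(CC)CC)/C=C(/C)I | intermediate
12 | methyl (2Z,4R,5Z)-3-ethenyl-6-iodo-4-(triethylsilyloxy)-2-[(triisopropylsilyloxy)methyl]hepta-2,5-dienoate | COC(=O)/C(CO[Si](C(C)C)(C(C)C)C(C)C)=C(/C=C)[C@H](O[Si](CC)(CC)CC)/C=C(/C)I | intermediate
13 | methyl (2Z,4R,5Z)-3-ethenyl-4-hydroxy-6-iodo-2-[(triisopropylsilyloxy)methyl]hepta-2,5-dienoate (hydroxy ester) | COC(=O)/C(CO[Si](C(C)C)(C(C)C)C(C)C)=C(/C=C)[C@H](O)/C=C(/C)I | intermediate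
14 | (5R)-4-ethenyl-5-[(1Z)-2-iodoprop-1-en-1-yl]-3-[(triisopropylsilyloxy)methyl]furan-2(5H)-one | C=CC1=C(CO[Si](C(C)C)(C(C)C)C(C)C)C(=O)O[C@@H]1/C=C(/C)I | intermediate
15 | (2R)-2-[(1Z)-2-iodoprop-1-en-1-yl]-5-oxo-4-[(triisopropylsilyloxy)methyl]-2,5-dihydrofuran-3-carbaldehyde | O=CC1=C(CO[Si](C(C)C)(C(C)C)C(C)C)C(=O)O[C@@H]1/C=C(/C)I | intermediate
16 | (1-ethoxycyclopropoxy)trimethylsilane | CCOC1(O[Si](C)(C)C)CC1 | starting material
17 | isopropenylmagnesium bromide | C=C(C)[Mg]Br | starting material
18 | 1-ethoxycyclopropan-1-ol | CCOC1(O)CC1 | intermediate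
19 | cyclopropanone | O=C1CC1 | intermediate
20 | 1-(prop-1-en-2-yl)cyclopropan-1-ol | C=C(C)C1(O)CC1 | intermediate
21 | dilithio dianion of 20 (lithium alkoxide, allyllithium) | [Li]CC(=C)C1(O[Li])CC1 | intermediate
22 | 1-[3-(tributylstannyl)prop-1-en-2-yl]cyclopropan-1-ol | C=C(C[Sn](CCCC)(CCCC)CCCC)C1(O)CC1 | intermediate
23 | tributyl{2-[1-(triethylsilyloxy)cyclopropyl]prop-2-en-1-yl}stannane | C=C(C[Sn](CCCC)(CCCC)CCCC)C1(O[Si](CC)(CC)CC)CC1 | intermediate
24 | (5R)-4-{(1S)-1-hydroxy-3-[1-(triethylsilyloxy)cyclopropyl]but-3-en-1-yl}-5-[(1Z)-2-iodoprop-1-en-1-yl]-3-[(triisopropylsilyloxy)methyl]furan-2(5H)-one | C=C(C[C@H](O)C1=C(CO[Si](C(C)C)(C(C)C)C(C)C)C(=O)O[C@@H]1/C=C(/C)I)C2(O[Si](CC)(CC)CC)CC2 | intermediate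
25 | (5R)-4-{(1S)-1-(tert-butyldimethylsilyloxy)-3-[1-(triethylsilyloxy)cyclopropyl]but-3-en-1-yl}-5-[(1Z)-2-iodoprop-1-en-1-yl]-3-[(triisopropylsilyloxy)methyl]furan-2(5H)-one | C=C(C[C@H](O[Si](C)(C)C(C)(C)C)C1=C(CO[Si](C(C)C)(C(C)C)C(C)C)C(=O)O[C@@H]1/C=C(/C)I)C2(O[Si](CC)(CC)CC)CC2 | intermediate
26 | (5R)-4-[(1S)-1-(tert-butyldimethylsilyloxy)-3-(1-hydroxycyclopropyl)but-3-en-1-yl]-5-[(1Z)-2-iodoprop-1-en-1-yl]-3-[(triisopropylsilyloxy)methyl]furan-2(5H)-one | C=C(C[C@H](O[Si](C)(C)C(C)(C)C)C1=C(CO[Si](C(C)C)(C(C)C)C(C)C)C(=O)O[C@@H]1/C=C(/C)I)C2(O)CC2 | intermediate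
27 | alkenylpalladium cyclopropoxide, ten-membered oxapalladacycle (phosphine omitted) | C=C1C[C@H](O[Si](C)(C)C(C)(C)C)C2=C(CO[Si](C(C)C)(C(C)C)C(C)C)C(=O)O[C@@H]2/C=C(/C)[Pd]OC13CC3 | intermediate
28 | palladium homoenolate, eleven-membered palladacycle (phosphine omitted) | C=C1C[C@H](O[Si](C)(C)C(C)(C)C)C2=C(CO[Si](C(C)C)(C(C)C)C(C)C)C(=O)O[C@@H]2/C=C(/C)[Pd]CCC1=O | intermediate
29 | (6R,8S)-8-(tert-butyldimethylsilyloxy)-13-(triisopropylsilyloxy)-1-oxogermacra-4Z,7(11),10(14)-trien-12,6-olide | C=C1C[C@H](O[Si](C)(C)C(C)(C)C)C2=C(CO[Si](C(C)C)(C(C)C)C(C)C)C(=O)O[C@@H]2/C=C(/C)CCC1=O | intermediate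
30 | (6R,8S)-8,13-dihydroxy-1-oxogermacra-4Z,7(11),10(14)-trien-12,6-olide | C=C1C[C@H](O)C2=C(CO)C(=O)O[C@@H]2/C=C(/C)CCC1=O | intermediate
31 | (6R,8S)-8,13-diacetoxy-1-oxogermacra-4Z,7(11),10(14)-trien-12,6-olide (CNP0239761.1) | C=C1C[C@H](OC(C)=O)C2=C(COC(C)=O)C(=O)O[C@@H]2/C=C(/C)CCC1=O | target

**Step count**

Total step count: 16. Longest linear sequence: 13 (steps 1–7 and 11–16). The stannane arm (steps 8–10) is made in parallel.

**Steps most likely to fail**

1. **Step 14.**
   - What may go wrong: the medium-ring reductive elimination may be outrun by oligomerisation, Heck-type insertion into C10=C14 or β-hydride loss from the homoenolate. The base may also epimerise C6.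
   - Fallback: a B-alkyl Suzuki–Miyaura macrocyclisation at the C1 alcohol level (known chemistry). It sets out from 15 and comes back at 29.
   - Commercial methacrolein and 9 should give 2-methylpenta-1,4-dien-3-ol F1.
   - Its dianion (nBuLi, TMEDA) and Bu3SnCl should give 4-[(tributylstannyl)methyl]penta-1,4-dien-3-ol F2, and TESCl/imidazole should give its triethylsilyl ether F3.
   - Keck allylation of 15 by F3 under the conditions of step 11 should give the 8S homoallylic alcohol F4. Both C1 epimers form, which is of no consequence. TBSOTf/2,6-lutidine should then give the C8 silyl ether F5.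
   - Dicyclohexylborane should hydroborate only the monosubstituted C2=C3 alkene to the alkyl(dicyclohexyl)borane F6.
   - F6 is added slowly to PdCl2(dppf), AsPh3 and Cs2CO3 in DMF/THF/H2O and should close the ring to the macrocyclic C1 triethylsilyl ether F7.
   - PPTS in MeOH should free the macrocyclic allylic alcohol F8, and Dess–Martin periodinane should oxidise it to 29.

2. **Step 5.**
   - What may go wrong: carbon alkylation of the ester-stabilised alkenylcopper by the hindered chloromethyl ether may be sluggish, and geometry may erode through the allenolate form on warming.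
   - Fallback: C13 enters as a boron-bearing carbon and its oxygen is put in afterwards by oxidation. It sets out from 8 and comes back at 12.
   - The same carbocupration gives 11, which is trapped at low temperature with 2-(iodomethyl)-4,4,5,5-tetramethyl-1,3,2-dioxaborolane. This is the electrophile for which the tandem process is best documented, and it should give the 2-(alkoxycarbonyl)allylboronate F9.
   - NaBO3·4H2O in THF/H2O should oxidise the C–B bond to the allylic alcohol F10.
   - TIPSCl/imidazole should then give 12.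

3. **Step 11.**
   - What may go wrong: facial selectivity may be poor, or addition to the hindered, electron-poor aldehyde on the tetrasubstituted alkene may be slow.
   - Fallback: C8 is set by reduction instead of addition. It sets out from 15 and 23 and comes back at 24.
   - MgBr2·OEt2-promoted addition of 23 to 15 (CH2Cl2, −78 to −20 °C) should give the C8-epimeric homoallylic alcohol F11.
   - Dess–Martin periodinane should give the C8 ketone F12.
   - Corey–Bakshi–Shibata reduction with the (R)-methyl oxazaborolidine and catecholborane (toluene, −78 °C) treats the butenolide alkenyl group as the large substituent and should give the 8S alcohol 24.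

**Further compounds**

F1 | step 14 | 2-methylpenta-1,4-dien-3-ol | C=CC(O)C(C)=C
F2 | step 14 | 4-[(tributylstannyl)methyl]penta-1,4-dien-3-ol | C=CC(O)C(=C)C[Sn](CCCC)(CCCC)CCCC
F3 | step 14 | triethylsilyl ether of F2 | C=CC(O[Si](CC)(CC)CC)C(=C)C[Sn](CCCC)(CCCC)CCCC
F4 | step 14 | 8S homoallylic alcohol (C1 epimers) | C=CC(O[Si](CC)(CC)CC)C(=C)C[C@H](O)C1=C(CO[Si](C(C)C)(C(C)C)C(C)C)C(=O)O[C@@H]1/C=C(/C)I
F5 | step 14 | C8 tert-butyldimethylsilyl ether of F4 | C=CC(O[Si](CC)(CC)CC)C(=C)C[C@H](O[Si](C)(C)C(C)(C)C)C1=C(CO[Si](C(C)C)(C(C)C)C(C)C)C(=O)O[C@@H]1/C=C(/C)I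
F6 | step 14 | alkyl(dicyclohexyl)borane from F5 | C=C(C[C@H](O[Si](C)(C)C(C)(C)C)C1=C(CO[Si](C(C)C)(C(C)C)C(C)C)C(=O)O[C@@H]1/C=C(/C)I)C(CCB(C2CCCCC2)C2CCCCC2)O[Si](CC)(CC)CC
F7 | step 14 | macrocyclic C1 triethylsilyl ether | C=C1C[C@H](O[Si](C)(C)C(C)(C)C)C2=C(CO[Si](C(C)C)(C(C)C)C(C)C)C(=O)O[C@@H]2/C=C(/C)CCC1O[Si](CC)(CC)CC
F8 | step 14 | macrocyclic C1 allylic alcohol | C=C1C[C@H](O[Si](C)(C)C(C)(C)C)C2=C(CO[Si](C(C)C)(C(C)C)C(C)C)C(=O)O[C@@H]2/C=C(/C)CCC1O
F9 | step 5 | 2-(alkoxycarbonyl)allylboronate | COC(=O)/C(CB1OC(C)(C)C(C)(C)O1)=C(/C=C)[C@H](O[Si](CC)(CC)CC)/C=C(/C)I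
F10 | step 5 | C13 allylic alcohol | COC(=O)/C(CO)=C(/C=C)[C@H](O[Si](CC)(CC)CC)/C=C(/C)I
F11 | step 11 | C8-epimeric homoallylic alcohol | C=C(CC(O)C1=C(CO[Si](C(C)C)(C(C)C)C(C)C)C(=O)O[C@@H]1/C=C(/C)I)C2(O[Si](CC)(CC)CC)CC2
F12 | step 11 | C8 ketone | C=C(CC(=O)C1=C(CO[Si](C(C)C)(C(C)C)C(C)C)C(=O)O[C@@H]1/C=C(/C)I)C2(O[Si](CC)(CC)CC)CC2
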